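**Retrosynthetic overview**

1. Vismiaphenone F is traced back to its 4'-O-triisopropylsilyl ether; the last step is a fluoride desilylation.
2. Key disconnection: the C4–C4a bond of the 2H-pyran and the C8–CH2 bond of the prenyl group are both traced back to O-bound tertiary groups on one benzophenone, a 1,1-dimethylpropargyl ether on the future O1 and a 1,1-dimethylallyl ether on the future 7-OH. One heating (allyl Claisen, then propargyl Claisen, 1,5-H shift and oxa-6π closure) should place the prenyl group, close the pyran ring and free the chelated 7-OH.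
3. Enabling feature: ring A is a phloroglucinol in which each carbon side chain sits ortho to an oxygen. C8 lies between O7 and the O1-bearing C8a, C4a is the other ortho carbon of O1, and C6 (aroyl) blocks the second ortho carbon of O7, so each migrating group has a single destination once the faster allyl shift has filled C8.
4. The benzophenone comes from aryl Grignard addition to a 2,4,6-trioxygenated benzaldehyde followed by oxidation; that aldehyde comes from 2,4-dihydroxy-6-methoxybenzaldehyde by copper-catalysed propargylation of the free 4-OH and palladium-catalysed tert-allylation of the chelated 2-OH.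
5. Ring order: both benzene rings are bought; the pyran ring is the only ring made, in step 6.

Key step: step 6

Assumption: 2,4-dihydroxy-6-methoxybenzaldehyde, 3-chloro-3-methylbut-1-yne and (4-bromophenoxy)triisopropylsilane are taken as purchasable; the target has no stereocentre.

**Route**

Step 1
Reactants: 1 2-methylbut-3-en-2-ol
Product: 3 tert-butyl 2-methylbut-3-en-2-yl carbonate, via lithium alkoxide 2 (not isolated)
Conditions: n-BuLi, THF, 0 °C; then Boc2O, 0 °C to rt
Reagents that add atoms: di-tert-butyl dicarbonate (Boc2O), CC(C)(C)OC(=O)OC(=O)OC(C)(C)C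
Why: Alkoxide acylation, in which the lithium alkoxide of the tertiary allylic alcohol attacks Boc2O to give the mixed carbonate that serves as precursor of a 1,1-dimethylallyl palladium electrophile.

Step 2
Reactants: 4 2,4-dihydroxy-6-methoxybenzaldehyde; 5 3-chloro-3-methylbut-1-yne
Product: 6 2-hydroxy-6-methoxy-4-[(2-methylbut-3-yn-2-yl)oxy]benzaldehyde
Conditions: DBU, CuCl2·2H2O (cat.), MeCN, 0 °C
Reagents that add atoms: none
Why: Copper-catalysed propargylic etherification (substitution through a copper acetylide-derived electrophile), in which only the 4-OH, para to the aldehyde and not hydrogen-bonded, should be alkylated while the chelated 2-OH stays free.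

Step 3
Reactants: 6 2-hydroxy-6-methoxy-4-[(2-methylbut-3-yn-2-yl)oxy]benzaldehyde; 3 tert-butyl 2-methylbut-3-en-2-yl carbonate
Product: 7 2-methoxy-6-[(2-methylbut-3-en-2-yl)oxy]-4-[(2-methylbut-3-yn-2-yl)oxy]benzaldehyde
Conditions: Pd(PPh3)4 (cat.), THF, 0 °C
Reagents that add atoms: none
Why: Tsuji–Trost-type decarboxylative allylic etherification, in which zerovalent palladium ionises the carbonate, the tert-butoxide set free deprotonates the chelated phenol and the phenoxide attacks the more substituted terminus of the 1,1-dimethylallyl palladium cation under kinetic control at low temperature to give the tertiary aryl ether.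

Step 4
Reactants: 7 2-methoxy-6-[(2-methylbut-3-en-2-yl)oxy]-4-[(2-methylbut-3-yn-2-yl)oxy]benzaldehyde; 8 (4-bromophenoxy)triisopropylsilane
Product: 11 rac-{2-methoxy-6-[(2-methylbut-3-en-2-yl)oxy]-4-[(2-methylbut-3-yn-2-yl)oxy]phenyl}{4-[(triisopropylsilyl)oxy]phenyl}methanol, via arylmagnesium bromide 9 (not isolated), via bromomagnesium alkoxide 10 (not isolated)
Conditions: 8, Mg, THF, rt; then 7, −20 to 0 °C; then H2O
Reagents that add atoms: none
Why: Grignard 1,2-addition, in which an aryl magnesium bromide should add to the aldehyde much faster than it deprotonates the terminal alkyne at low temperature; the new carbinol stereocentre forms without control (racemic) and is removed by the oxidation in step 5.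

Step 5
Reactants: 11 rac-{2-methoxy-6-[(2-methylbut-3-en-2-yl)oxy]-4-[(2-methylbut-3-yn-2-yl)oxy]phenyl}{4-[(triisopropylsilyl)oxy]phenyl}methanol
Product: 12 {2-methoxy-6-[(2-methylbut-3-en-2-yl)oxy]-4-[(2-methylbut-3-yn-2-yl)oxy]phenyl}{4-[(triisopropylsilyl)oxy]phenyl}methanone
Conditions: Dess–Martin periodinane, NaHCO3, CH2Cl2, 0 °C to rt
Reagents that add atoms: none
Why: Dess–Martin oxidation of a doubly benzylic secondary alcohol under buffered, non-acidic conditions that should leave the terminal alkyne, both tertiary ethers and the silyl ether untouched.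

Step 6
Reactants: 12 {2-methoxy-6-[(2-methylbut-3-en-2-yl)oxy]-4-[(2-methylbut-3-yn-2-yl)oxy]phenyl}{4-[(triisopropylsilyl)oxy]phenyl}methanone
Product: 16 [7-hydroxy-5-methoxy-2,2-dimethyl-8-(3-methylbut-2-en-1-yl)-2H-chromen-6-yl]{4-[(triisopropylsilyl)oxy]phenyl}methanone, via prenylphenol propargyl ether 13 (not isolated), via ortho-allenylphenol 14 (not isolated), via ortho-quinone methide 15 (not isolated)
Conditions: PhNEt2, 110 °C, then 180 °C, argon
Reagents that add atoms: none
Why: Tandem aromatic Claisen cascade: (1) at about 110 °C the tertiary allyl ether on the oxygen ortho to the ketone undergoes a [3,3] shift with allyl inversion to its only free ortho carbon (the other one carries the aroyl group) and enolises to the chelated prenylphenol 13; (2) at 180 °C the 1,1-dimethylpropargyl ether undergoes the slower propargyl Claisen [3,3] shift to the one ortho carbon that still carries hydrogen, which joins the alkyne terminus to the ring carbon beside the methoxy group, and enolisation gives allenylphenol 14; (3) a 1,5-hydrogen shift from the phenol to the central allene carbon gives the (Z)-ortho-quinone methide 15, which closes by thermal disrotatory oxa-6π electrocyclisation to the 2,2-dimethyl-2H-pyran. Each event is the known thermal behaviour of aryl 1,1-dimethylallyl ethers (to ortho-prenylphenols) and of aryl 1,1-dimethylpropargyl ethers (to 2,2-dimethylchromenes), and the step only runs them in sequence in one flask. The six-membered pyran ring is closed in the sense of a net 6-endo attack of the arene carbon on the alkyne terminus, the C–C bond arising in the cyclic [3,3] transition state and the O–C bond being re-formed in the electrocyclisation. No stereocentre is created. The selectivity needed is positional and is secured by the substrate: the aroyl-bearing carbon blocks one ortho position of the allyl ether so the prenyl group can only land between the two oxygens, the tertiary allyl ether rearranges at a clearly lower temperature than the propargyl ether, the propargyl ether then has a single free ortho carbon, and even a premature propargyl shift should prefer that same less hindered carbon beside the methoxy group, while the weakly basic amine solvent suppresses acid-triggered loss of the tertiary groups.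

Step 7
Reactants: 16 [7-hydroxy-5-methoxy-2,2-dimethyl-8-(3-methylbut-2-en-1-yl)-2H-chromen-6-yl]{4-[(triisopropylsilyl)oxy]phenyl}methanone
Product: 17 Vismiaphenone F, [7-hydroxy-5-methoxy-2,2-dimethyl-8-(3-methylbut-2-en-1-yl)-2H-chromen-6-yl](4-hydroxyphenyl)methanone
Conditions: Bu4NF, AcOH, THF, 0 °C
Reagents that add atoms: none
Why: Fluoride-mediated cleavage of an aryl silyl ether, which should be fast for a phenol para to a ketone and, with buffered fluoride, should not touch the chromene, the prenyl group or the methyl ether.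

**Compound list**

1 | 2-methylbut-3-en-2-ol | C=CC(C)(C)O | starting material
2 | lithium 2-methylbut-3-en-2-olate (formed in the flask) | C=CC(C)(C)O[Li] | intermediate
3 | tert-butyl 2-methylbut-3-en-2-yl carbonate | C=CC(C)(C)OC(=O)OC(C)(C)C | intermediate
4 | 2,4-dihydroxy-6-methoxybenzaldehyde | COc1cc(O)cc(O)c1C=O | starting material
5 | 3-chloro-3-methylbut-1-yne | C#CC(C)(C)Cl | starting material
6 | 2-hydroxy-6-methoxy-4-[(2-methylbut-3-yn-2-yl)oxy]benzaldehyde | COc1cc(OC(C)(C)C#C)cc(O)c1C=O | intermediate
7 | 2-methoxy-6-[(2-methylbut-3-en-2-yl)oxy]-4-[(2-methylbut-3-yn-2-yl)oxy]benzaldehyde | COc1cc(OC(C)(C)C#C)cc(OC(C)(C)C=C)c1C=O | intermediate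
8 | (4-bromophenoxy)triisopropylsilane | CC(C)[Si](Oc1ccc(Br)cc1)(C(C)C)C(C)C | starting material
9 | {4-[(triisopropylsilyl)oxy]phenyl}magnesium bromide (formed in the flask) | CC(C)[Si](Oc1ccc([Mg]Br)cc1)(C(C)C)C(C)C | intermediate
10 | bromomagnesium alkoxide of carbinol 11 (racemic, formed in the flask) | COc1cc(OC(C)(C)C#C)cc(OC(C)(C)C=C)c1C(O[Mg]Br)c1ccc(O[Si](C(C)C)(C(C)C)C(C)C)cc1 | intermediate
11 | rac-{2-methoxy-6-[(2-methylbut-3-en-2-yl)oxy]-4-[(2-methylbut-3-yn-2-yl)oxy]phenyl}{4-[(triisopropylsilyl)oxy]phenyl}methanol | COc1cc(OC(C)(C)C#C)cc(OC(C)(C)C=C)c1C(O)c1ccc(O[Si](C(C)C)(C(C)C)C(C)C)cc1 | intermediate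
12 | {2-methoxy-6-[(2-methylbut-3-en-2-yl)oxy]-4-[(2-methylbut-3-yn-2-yl)oxy]phenyl}{4-[(triisopropylsilyl)oxy]phenyl}methanone | COc1cc(OC(C)(C)C#C)cc(OC(C)(C)C=C)c1C(=O)c1ccc(O[Si](C(C)C)(C(C)C)C(C)C)cc1 | intermediate
13 | {2-hydroxy-6-methoxy-3-(3-methylbut-2-en-1-yl)-4-[(2-methylbut-3-yn-2-yl)oxy]phenyl}{4-[(triisopropylsilyl)oxy]phenyl}methanone (formed in the flask) | COc1cc(OC(C)(C)C#C)c(CC=C(C)C)c(O)c1C(=O)c1ccc(O[Si](C(C)C)(C(C)C)C(C)C)cc1 | intermediate
14 | {2,4-dihydroxy-6-methoxy-5-(3-methylbuta-1,2-dien-1-yl)-3-(3-methylbut-2-en-1-yl)phenyl}{4-[(triisopropylsilyl)oxy]phenyl}methanone (formed in the flask) | COc1c(C=C=C(C)C)c(O)c(CC=C(C)C)c(O)c1C(=O)c1ccc(O[Si](C(C)C)(C(C)C)C(C)C)cc1 | intermediate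
15 | (6Z)-3-hydroxy-5-methoxy-2-(3-methylbut-2-en-1-yl)-6-(3-methylbut-2-en-1-ylidene)-4-{4-[(triisopropylsilyl)oxy]benzoyl}cyclohexa-2,4-dien-1-one (ortho-quinone methide, formed in the flask) | COC1=C(C(=O)c2ccc(O[Si](C(C)C)(C(C)C)C(C)C)cc2)C(O)=C(CC=C(C)C)C(=O)/C1=C\C=C(C)C | intermediate
16 | [7-hydroxy-5-methoxy-2,2-dimethyl-8-(3-methylbut-2-en-1-yl)-2H-chromen-6-yl]{4-[(triisopropylsilyl)oxy]phenyl}methanone | COc1c2c(c(CC=C(C)C)c(O)c1C(=O)c1ccc(O[Si](C(C)C)(C(C)C)C(C)C)cc1)OC(C)(C)C=C2 | intermediate
17 | Vismiaphenone F, [7-hydroxy-5-methoxy-2,2-dimethyl-8-(3-methylbut-2-en-1-yl)-2H-chromen-6-yl](4-hydroxyphenyl)methanone | COc1c2c(c(CC=C(C)C)c(O)c1C(=O)c1ccc(O)cc1)OC(C)(C)C=C2 | target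

**Step count and risks**

Total step count: 7. Longest linear sequence: 6 steps (4 to 17 through steps 2 to 7; the branch 1 to 3 joins in step 3 and is equally long).

Steps most likely to fail:

1. Step 6. During the hotter second stage the propargyl shift may be too slow to outrun thermal loss of the tertiary groups (extrusion of isoprene or of the enyne) and degradation of the ortho-prenylphenol. The fallback sets out from 12 and comes back at 16. Heating 12 only to 110 °C in toluene should stop at prenylphenol 13, which is isolated. The pyran ring is then closed not by a sigmatropic shift but by π-acid catalysis with Ph3PAuNTf2 (cat.) in CH2Cl2 at rt, a 6-endo-dig hydroarylation of the aryl propargyl ether at its only unsubstituted ortho carbon, which is a known way from aryl propargyl ethers to 2H-chromenes. This fallback makes no compound outside the list (F0).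

2. Step 3. The kinetic tertiary ether may be re-ionised by zerovalent palladium and drift to the linear prenyl ether, capture by the hindered chelated phenoxide may be slow, and the propargyl aryl ether may itself be ionised. The fallback sets out from 4 and comes back at 7; the tertiary allyl ether is made without palladium, as a propargyl ether that is half-reduced before the second alkyne is introduced. TIPSCl and imidazole in DMF should silylate only the non-chelated 4-OH to give 2-hydroxy-6-methoxy-4-[(triisopropylsilyl)oxy]benzaldehyde F1. Copper-catalysed propargylation of the 2-OH with 5 (DBU, CuCl2·2H2O, MeCN) should give 2-methoxy-6-[(2-methylbut-3-yn-2-yl)oxy]-4-[(triisopropylsilyl)oxy]benzaldehyde F2. Semihydrogenation (H2, Pd/CaCO3 poisoned with Pb(OAc)2, quinoline, EtOAc) should give 2-methoxy-6-[(2-methylbut-3-en-2-yl)oxy]-4-[(triisopropylsilyl)oxy]benzaldehyde F3. Bu4NF/AcOH should free the 4-OH to give 4-hydroxy-2-methoxy-6-[(2-methylbut-3-en-2-yl)oxy]benzaldehyde F4, and propargylation with 5 as in step 2 should give 7.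

3. Step 4. The aryl Grignard reagent may deprotonate the terminal alkyne in competition with slow addition to the di-ortho-substituted aldehyde, and the very electron-rich benzhydrol may ionise on work-up or during oxidation. The fallback sets out from 7 and comes back at 16; the thermal cascade is run first on the aldehyde, whose formyl group blocks the same ortho carbon as the aroyl group, so that no alkyne is left when the organometallic reagent is used. Heating 7 (PhNEt2, 110 °C, then 180 °C) should lead through prenylphenol aldehyde F5, allenylphenol aldehyde F6 and quinone methide aldehyde F7 (none isolated) to 7-hydroxy-5-methoxy-2,2-dimethyl-8-(3-methylbut-2-en-1-yl)-2H-chromene-6-carbaldehyde F8. Reagent 9 (2.2 equiv, the first equivalent being consumed by the phenol) should add to give racemic diol F9, and MnO2 (CH2Cl2, rt) should oxidise the doubly benzylic alcohol to 16.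

**Further compounds**

F0 | step 6 | none | none
F1 | step 3 | 2-hydroxy-6-methoxy-4-[(triisopropylsilyl)oxy]benzaldehyde | COc1cc(O[Si](C(C)C)(C(C)C)C(C)C)cc(O)c1C=O
F2 | step 3 | 2-methoxy-6-[(2-methylbut-3-yn-2-yl)oxy]-4-[(triisopropylsilyl)oxy]benzaldehyde | COc1cc(O[Si](C(C)C)(C(C)C)C(C)C)cc(OC(C)(C)C#C)c1C=O
F3 | step 3 | 2-methoxy-6-[(2-methylbut-3-en-2-yl)oxy]-4-[(triisopropylsilyl)oxy]benzaldehyde | COc1cc(O[Si](C(C)C)(C(C)C)C(C)C)cc(OC(C)(C)C=C)c1C=O
F4 | step 3 | 4-hydroxy-2-methoxy-6-[(2-methylbut-3-en-2-yl)oxy]benzaldehyde | COc1cc(O)cc(OC(C)(C)C=C)c1C=O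
F5 | step 4 | 2-hydroxy-6-methoxy-3-(3-methylbut-2-en-1-yl)-4-[(2-methylbut-3-yn-2-yl)oxy]benzaldehyde (formed in the flask) | COc1cc(OC(C)(C)C#C)c(CC=C(C)C)c(O)c1C=O
F6 | step 4 | 2,4-dihydroxy-6-methoxy-5-(3-methylbuta-1,2-dien-1-yl)-3-(3-methylbut-2-en-1-yl)benzaldehyde (formed in the flask) | COc1c(C=C=C(C)C)c(O)c(CC=C(C)C)c(O)c1C=O
F7 | step 4 | (6Z)-3-hydroxy-1-methoxy-4-(3-methylbut-2-en-1-yl)-6-(3-methylbut-2-en-1-ylidene)-5-oxocyclohexa-1,3-diene-2-carbaldehyde (formed in the flask) | COC1=C(C=O)C(O)=C(CC=C(C)C)C(=O)/C1=C\C=C(C)C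
F8 | step 4 | 7-hydroxy-5-methoxy-2,2-dimethyl-8-(3-methylbut-2-en-1-yl)-2H-chromene-6-carbaldehyde | COc1c2c(c(CC=C(C)C)c(O)c1C=O)OC(C)(C)C=C2
F9 | step 4 | rac-6-(hydroxy{4-[(triisopropylsilyl)oxy]phenyl}methyl)-5-methoxy-2,2-dimethyl-8-(3-methylbut-2-en-1-yl)-2H-chromen-7-ol | COc1c2c(c(CC=C(C)C)c(O)c1C(O)c1ccc(O[Si](C(C)C)(C(C)C)C(C)C)cc1)OC(C)(C)C=C2
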